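## Structural features

The target 16 is a flavanone: benzene ring A is fused to the dihydropyranone ring C (O1, C2, C3, the C4 carbonyl, C4a, C8a) and carries a free hydroxyl at C7. Ring B is joined to C2 through its own C6; it is a 2,2-dimethyl-2H-chromene with a prenyl group at C8, ortho to the pyran oxygen. C2 is the only stereocentre and is R; it has no stereogenic neighbour, but it is benzylic, bound to O1, para-related through ring B to the pyran oxygen, and β to the C4 ketone. This makes it fragile: base or hot acid opens ring C by retro-oxa-Michael reaction to an achiral hydroxychalcone, and strong acid can ionise the C2–O1 bond. The prenyl alkene and the chromene C3=C4 alkene rule out hydrogenolysis, electrophilic oxidants and strong protic acid, and the C7 phenol is an unwanted acid and nucleophile in base-mediated steps. The real difficulty is therefore not the C6–C3–C6 skeleton but setting C2 in high enantiopurity and never again exposing it to a C4 carbonyl and a base together. The key step exploits three facts: O1 links C2 to C8a, C8a is ortho to C4a (which bears C4), and C2 and C4 are 1,3-related. Ring C is thus a cyclised 1,3-diaryl-propane-1,3-diol, whose carbinols come from a 1,3-diketone and whose O1–C8a bond can be made by aryl C–O coupling onto a C8a bromide while C4 is still an alcohol.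

## Logic of the disconnections

16 ⇒ 15. The C7 oxygen is reconnected to its acetal protecting group (O–CH2 bond). The free phenol would consume base in the condensation and act as an Ullmann nucleophile in the ring closure. Nothing is gained in skeleton, but the whole base-heavy sequence becomes possible. The forward step must remove the acetal without opening ring C or adding to the two alkenes, so dilute acid near room temperature is required.

15 ⇒ 14. The C4 carbonyl is taken back to a carbinol. With C4 as an alcohol there is no enolisable ketone next to C2, so ring opening, retro-aldol cleavage and dehydration are impossible in the preceding hot, basic step. The forward step must be a mild, non-basic oxidation of the single free hydroxyl.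

14 ⇒ 13 (key). The O1–C8a bond is cut. This takes C2 out of the ring and places it on an open chain, where it can be set by carbonyl reduction and is not touched by the ring closure. Ring C disappears and the problem becomes a 1,3-diol carrying an aryl bromide. The forward C–O coupling must use the C2 hydroxyl and not the C4 hydroxyl, must be intramolecular, and must leave both carbinol carbons and both alkenes alone.

13 ⇒ 11 (through 12). The C–H bonds at C2 and C4 are removed, giving an achiral 1,3-diketone. One chiral catalyst then sets both carbinols; only C2 matters for 16, because C4 is oxidised later, so a C4 epimer carried forward would converge at 15. The forward reduction must be selective for C=O over C=C and C–Br and must be catalyst-controlled at both carbonyls.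

11 ⇒ 2 + 10. The C2–C3 bond is cut (crossed Claisen condensation). The molecule splits into a ring A methyl ketone and a ring B ester of similar size. Only one partner is enolisable, which makes the crossing clean, but the ester is electron-rich and slow, and the product enolate must not displace the ortho bromide.

2 ⇒ 1. The acetal O–CH2 bond is removed to reach the commercial bromohydroxy ketone; the forward step is a routine phenol protection.

10 ⇒ 7 (through 8 and 9). The pyran ring of ring B is opened at the bond between the arene carbon (chromene C4a) and C4. The ring reduces to an aryl 1,1-dimethylpropargyl ether, which returns to the chromene by propargyl Claisen rearrangement, hydrogen shift and oxa-electrocyclisation. The rearrangement must go to an ortho carbon bearing hydrogen; only one exists, because the other is prenylated.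

7 ⇒ 5 + 6. The ether bond between the phenol oxygen and the tertiary propargylic carbon is cut. The forward step needs substitution at a tertiary centre without elimination, which copper catalysis provides.

5 ⇒ 3 + 4. The bond between the arene and the prenyl CH2 is cut, leaving two bulk chemicals. The forward alkylation must occur at carbon and not oxygen, once and not twice, and through the primary terminus of the allyl unit.

## Other disconnections considered

Alternative 1: The cut removes ring A by breaking C4a–C5 and C8–C8a. It leaves the (R)-2-aryl-2,3-dihydropyran-4-one A2, which carries a phenylsulfinyl group on the carbon that becomes C4a, and the diene A3, (E)-1-methoxy-3-(trimethylsilyloxy)buta-1,3-diene.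

- Forward step: A2 and A3 would be heated in toluene. The CH2 terminus of A3 should bond to the oxygen-bearing enone carbon (future C8a) and the methoxy-bearing terminus to the sulfinyl-bearing carbon (future C4a). Syn-elimination of the sulfur group and 1,4-loss of the methoxy group would then aromatise ring A to A1, the 7-O-trimethylsilyl ether of 16.
- In favour: A2 could come from the ring B aldehyde A4 (10 at the aldehyde oxidation level) and the same diene A3 by a catalytic asymmetric hetero-Diels–Alder reaction, followed by sulfenylation at C5 and oxidation at sulfur. The polarisation of A3 places the oxygen at C7, and the C4 ketone is present throughout. The silyl ether of A1 should fall to the phenol on mild work-up, so the end game needs neither an oxidation nor an acid deprotection; on this point the alternative is better than the chosen plan.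
- Against: the dienophile is a vinylogous ester, electron-rich at the carbon that must accept the diene and activated only by the sulfinyl group, so prolonged heating is likely. C2 in A2 and A1 is β to a ketone and on a p-alkoxyphenyl ring, so thermal ring opening and the acid released on aromatisation both threaten it. The sulfide oxidation must also spare the prenyl and chromene alkenes.
- Comparison: structurally both plans are convergent and use the same ring B unit. Mechanistically the chosen plan sets C2 by catalyst-controlled hydride delivery and never combines a C4 carbonyl with base, whereas here the stereocentre must survive the hottest step beside a ketone. In step count the two are about equal (eight to nine operations), since sulfenylation and S-oxidation offset the saved redox and deprotection steps.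

Alternative 2: The cut removes rings A and C together by breaking C4a–C8a, C5–C6 and C7–C8. It leaves the chiral diyne A6, whose C2 carbon carries an ethynyl ether on oxygen and, through C3, a terminal ynone, and the two-carbon partner A7, (triisopropylsilyloxy)ethyne.

- Forward step: [Rh(cod)2]BF4 with BINAP near room temperature would couple the two alkynes of A6 to a rhodacyclopentadiene (C4a–C8a, ring C), insert A7 and eliminate reductively to form ring A, giving A5, the 7-O-triisopropylsilyl ether of 16.
- In favour: one step builds two rings and three C–C bonds with full atom economy under neutral conditions, the C4 ketone is in place, and only a desilylation remains. On convergence of the ring-forming event, redox economy and mildness of the key step, the alternative is better than the chosen plan.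
- Against: A6 is a β-alkoxy ynone whose leaving group would be an ynolate, so simple enolisation invites E1cB loss of the stereocentre. Secondary p-alkoxybenzyl ethynyl ethers are prone to sigmatropic and retro-ene decomposition. Making an ethynyl ether on a secondary alcohol needs strongly basic chemistry that the ketone or its precursor must survive. The position of the silyloxy group (C7 and not C6) rests on a modest electronic difference between the two ends of the rhodacycle. The chiral ligand creates no stereocentre, so C2 must already be set, for example by an asymmetric addition to A4.
- Comparison: structurally the alternative is more ambitious, but A6 is far less stable than 13. Mechanistically the chosen C–O coupling has one possible ring size and no regiochemical question, whereas the cyclotrimerisation has two regiochemical outcomes. In step count the alternative is short after A6 (two steps to 16), but the way to A6 from A4 is estimated at six to eight steps, so it is unlikely to undercut nine steps overall.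

Alternative 3: The cut is the C2–C3 bond. 16 is traced to the racemic mixed acetal A9, a 2-aryl-4-methylene-4H-1,3-benzodioxine with the C7 oxygen as its tert-butyldimethylsilyl ether; C2 is the acetal carbon and the exocyclic methylene is the future C3.

- Forward step: a chiral aluminium Lewis acid made from AlMe3 and an enantiopure 3,3'-bis(triphenylsilyl)-1,1'-bi-2-naphthol would ionise the C2–O3 bond to an aryloxycarbenium ion tethered through O1 to an aluminium enolate. The enolate carbon would then close on C2 (Petasis–Ferrier-type shift) to give A8, the 7-O-tert-butyldimethylsilyl ether of 16. Both enantiomers of A9 pass through the same planar cation, so the ligand on aluminium would decide C2.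
- In favour: A9 should be available from A4 in about two steps (acetalisation with the matching salicylic acid partner, then methylenation of the lactone carbonyl). No enantiopure intermediate has to be made or guarded, the ketone and the stereocentre appear together, and nothing is oxidised afterwards. On step count (about seven) and redox economy the alternative is better than the chosen plan.
- Against: absolute control of such a shift by a chiral aluminium reagent has no close precedent and would have to be developed. The cation is a strongly stabilised p-alkoxybenzylic one, only loosely held by the chiral enolate, which is the worst case for face selection. The Lewis acid is needed in stoichiometric amount, stays on the product ketone and could reopen ring C. The electron-rich alkenes of ring B are competing nucleophiles, and A9 is hydrolytically delicate.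
- Comparison: both plans use the same ring B unit and neither needs a chiral starting material, so they are equal there. The chosen plan is about two steps longer, but each step is a known reaction type on this substrate class and C2 is set by a reduction of predictable sense. The alternative concentrates all stereochemical risk in one undeveloped final step.

Key step: step 7

Remarks on the chemistry before the steps:

- Descriptor check: the (R,R) catalyst gives R carbinols at both aryl ketones; ring closure changes neither descriptor; (2R,4R)-14 has the C4 hydroxyl cis to the C2 aryl group; oxidation leaves (2R)-16. No correction of the structures is needed.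
- Design choices: the bromide and the acetal protecting group are kept. The oxidation after the key step uses Dess–Martin periodinane instead of a heterogeneous oxidant, for reliability.
- Assumption: in step 6 the carbonyl next to the bromoaryl ring, the more electrophilic one, is reduced first (12); the order does not affect 13. Compound 11 is drawn as the diketo tautomer, although it should exist largely as the enol.

## Route

Step 1
Reactants: 1 1-(2-bromo-4-hydroxyphenyl)ethanone
Product: 2 1-[2-bromo-4-(methoxymethoxy)phenyl]ethanone
Conditions: MOMCl, i-Pr2NEt, CH2Cl2, 0 °C → rt
Reagents that add atoms: chloromethyl methyl ether, COCCl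
Why: O-Alkylation of the phenol by the chloromethyl ether (acetal protection); the acetal withstands NaH, the ruthenium hydride and hot Cs2CO3, and it masks a phenol that would otherwise consume base in step 5 and compete as a nucleophile in step 7.

Step 2
Reactants: 3 methyl 4-hydroxybenzoate; 4 1-bromo-3-methylbut-2-ene (prenyl bromide)
Product: 5 methyl 4-hydroxy-3-(3-methylbut-2-en-1-yl)benzoate
Conditions: NaH (1 equiv), toluene, 0 °C → rt
Reagents that add atoms: none
Why: ortho-C-Alkylation of a sodium phenoxide in a non-polar solvent: the aggregated, tightly ion-paired phenoxide is shielded at oxygen and the bromide is delivered to the ortho carbon at its primary terminus, so the linear prenyl group results after tautomerisation; the para position is blocked by the ester and a slight excess of 3 limits double alkylation.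

Step 3
Reactants: 5 methyl 4-hydroxy-3-(3-methylbut-2-en-1-yl)benzoate; 6 3-chloro-3-methylbut-1-yne
Product: 7 methyl 4-[(2-methylbut-3-yn-2-yl)oxy]-3-(3-methylbut-2-en-1-yl)benzoate
Conditions: CuCl2·2H2O (cat.), DBU, MeCN, 0 °C
Reagents that add atoms: none
Why: Copper-catalysed propargylic etherification: the copper acetylide of 6 loses chloride to an allenylidene-type electrophile that the phenoxide captures at the tertiary carbon, avoiding the elimination that plain Williamson conditions would favour; an acidic phenol such as 5 is a good partner.

Step 4
Reactants: 7 methyl 4-[(2-methylbut-3-yn-2-yl)oxy]-3-(3-methylbut-2-en-1-yl)benzoate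
Product: 10 methyl 2,2-dimethyl-8-(3-methylbut-2-en-1-yl)-2H-chromene-6-carboxylate, via allenylphenol 8 (not isolated), via quinone methide 9 (not isolated)
Conditions: PhNEt2, 190 °C
Reagents that add atoms: none
Why: Aromatic propargyl Claisen rearrangement to the only hydrogen-bearing ortho carbon and tautomerisation give 8, a 1,5-hydrogen shift from the hydroxyl to the central allene carbon gives 9, and 6π oxa-electrocyclisation closes the dimethylpyran; a shift to the prenylated ortho carbon is reversible and unproductive, and the weakly basic solvent protects the prenyl group from acid.

Step 5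
Reactants: 2 1-[2-bromo-4-(methoxymethoxy)phenyl]ethanone; 10 methyl 2,2-dimethyl-8-(3-methylbut-2-en-1-yl)-2H-chromene-6-carboxylate
Product: 11 1-[2-bromo-4-(methoxymethoxy)phenyl]-3-[2,2-dimethyl-8-(3-methylbut-2-en-1-yl)-2H-chromen-6-yl]propane-1,3-dione
Conditions: NaH (3 equiv), THF, 0 → 60 °C (2 added slowly); then AcOH
Reagents that add atoms: none
Why: Crossed Claisen condensation: only 2 can enolise, its sodium enolate adds to the non-enolisable ester 10, and irreversible deprotonation of the 1,3-diketone drives the reaction; slow addition of 2 limits its self-aldol reaction, and THF at moderate temperature keeps the diketone enolate from displacing the ortho bromide.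

Step 6
Reactants: 11 1-[2-bromo-4-(methoxymethoxy)phenyl]-3-[2,2-dimethyl-8-(3-methylbut-2-en-1-yl)-2H-chromen-6-yl]propane-1,3-dione
Product: 13 (1R,3R)-1-[2-bromo-4-(methoxymethoxy)phenyl]-3-[2,2-dimethyl-8-(3-methylbut-2-en-1-yl)-2H-chromen-6-yl]propane-1,3-diol, via hydroxy ketone 12 (not isolated)
Conditions: RuCl(p-cymene)[(R,R)-TsDPEN] (2 mol %), HCO2H–Et3N (5:2), CH2Cl2, 35 °C
Reagents that add atoms: none
Why: Noyori–Ikariya asymmetric transfer hydrogenation, applied twice: the divalent ruthenium hydride and its N–H deliver hydride and proton to each aryl ketone through an outer-sphere six-membered transition state in which a CH–π contact between the cymene ligand and the ketone's aryl ring selects the face, so the (R,R) catalyst should give an R carbinol at both carbons and hence the anti diol. The mechanism reduces only polar C=O bonds, so both alkenes and the aryl bromide are untouched; the ring B carbinol (future C2) is the centre that counts, since the other is erased in step 8.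

Step 7
Reactants: 13 (1R,3R)-1-[2-bromo-4-(methoxymethoxy)phenyl]-3-[2,2-dimethyl-8-(3-methylbut-2-en-1-yl)-2H-chromen-6-yl]propane-1,3-diol
Product: 14 (2R,4R)-2-[2,2-dimethyl-8-(3-methylbut-2-en-1-yl)-2H-chromen-6-yl]-7-(methoxymethoxy)-3,4-dihydro-2H-chromen-4-ol
Conditions: CuI (10 mol %), 1,10-phenanthroline (20 mol %), Cs2CO3 (2 equiv), degassed toluene (0.05 M), 110 °C, Ar
Reagents that add atoms: none
Why: Ullmann-type intramolecular C–O coupling; the closest known reaction type is the copper/phenanthroline O-arylation of aliphatic alcohols with aryl halides, used intramolecularly to make chromans. Cs2CO3 generates the C2 alkoxide, which binds phenanthroline-ligated monovalent copper; oxidative addition into C8a–Br gives a trivalent copper aryl alkoxide in a seven-membered chelate, and reductive elimination forms O1–C8a. Ring C closes as a six-membered ring by this reductive elimination, formally a 6-exo attack of oxygen on the sp2 carbon C8a. No stereocentre is created: only O–H and C–Br bonds change, so C2 stays R and C4 stays R, which puts the C4 hydroxyl cis to the C2 aryl group in 14. Chemoselectivity between the two secondary benzylic hydroxyls is secured by ring size, because the C4 oxygen could reach C8a only through a four-membered ring. With C4 as a carbinol there is no enolisable ketone, so retro-aldol cleavage, dehydration to a chalcone and retro-oxa-Michael opening have no entry point under the hot basic conditions. Dilution and exclusion of oxygen should suppress intermolecular etherification and copper-mediated oxidation of the benzylic alcohols, and the alkenes and the aryl acetal are spectators.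

Step 8
Reactants: 14 (2R,4R)-2-[2,2-dimethyl-8-(3-methylbut-2-en-1-yl)-2H-chromen-6-yl]-7-(methoxymethoxy)-3,4-dihydro-2H-chromen-4-ol
Product: 15 (2R)-2-[2,2-dimethyl-8-(3-methylbut-2-en-1-yl)-2H-chromen-6-yl]-7-(methoxymethoxy)-2,3-dihydro-4H-chromen-4-one
Conditions: Dess–Martin periodinane, NaHCO3, CH2Cl2, 0 °C → rt
Reagents that add atoms: none
Why: Dess–Martin oxidation of the single free secondary benzylic alcohol (ligand exchange at hypervalent iodine, then removal of the carbinol hydrogen by acetate); the buffered, non-basic medium gives the β-aryloxy ketone no chance to open by retro-oxa-Michael reaction, so C2 is retained, and the alkenes and the acetal are inert to the reagent.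

Step 9
Reactants: 15 (2R)-2-[2,2-dimethyl-8-(3-methylbut-2-en-1-yl)-2H-chromen-6-yl]-7-(methoxymethoxy)-2,3-dihydro-4H-chromen-4-one
Product: 16 (2R)-2-[2,2-dimethyl-8-(3-methylbut-2-en-1-yl)-2H-chromen-6-yl]-7-hydroxy-2,3-dihydro-4H-chromen-4-one
Conditions: HCl (ca. 1.5 M), MeOH–THF, rt → 40 °C
Reagents that add atoms: none
Why: Acid-catalysed acetal solvolysis transfers the methoxymethyl group to methanol; in dilute acid near room temperature the flavanone should not open at a meaningful rate, so C2 is retained, and the prenyl group cannot cyclise because its neighbouring oxygen is an ether and not a phenol.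

## Compound list

1 | 1-(2-bromo-4-hydroxyphenyl)ethanone | CC(=O)c1ccc(O)cc1Br | starting material
2 | 1-[2-bromo-4-(methoxymethoxy)phenyl]ethanone | CC(=O)c1ccc(OCOC)cc1Br | intermediate
3 | methyl 4-hydroxybenzoate | COC(=O)c1ccc(O)cc1 | starting material
4 | 1-bromo-3-methylbut-2-ene (prenyl bromide) | CC(C)=CCBr | starting material
5 | methyl 4-hydroxy-3-(3-methylbut-2-en-1-yl)benzoate | COC(=O)c1ccc(O)c(CC=C(C)C)c1 | intermediate
6 | 3-chloro-3-methylbut-1-yne | CC(C)(Cl)C#C | starting material
7 | methyl 4-[(2-methylbut-3-yn-2-yl)oxy]-3-(3-methylbut-2-en-1-yl)benzoate | COC(=O)c1ccc(OC(C)(C)C#C)c(CC=C(C)C)c1 | intermediate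
8 | methyl 4-hydroxy-3-(3-methylbuta-1,2-dien-1-yl)-5-(3-methylbut-2-en-1-yl)benzoate | COC(=O)c1cc(C=C=C(C)C)c(O)c(CC=C(C)C)c1 | intermediate
9 | methyl 3-(3-methylbut-2-en-1-ylidene)-5-(3-methylbut-2-en-1-yl)-4-oxocyclohexa-1,5-diene-1-carboxylate | COC(=O)C1=CC(=CC=C(C)C)C(=O)C(CC=C(C)C)=C1 | intermediate
10 | methyl 2,2-dimethyl-8-(3-methylbut-2-en-1-yl)-2H-chromene-6-carboxylate | CC(C)=CCc1cc(C(=O)OC)cc2c1OC(C)(C)C=C2 | intermediate
11 | 1-[2-bromo-4-(methoxymethoxy)phenyl]-3-[2,2-dimethyl-8-(3-methylbut-2-en-1-yl)-2H-chromen-6-yl]propane-1,3-dione | CC(C)=CCc1cc(C(=O)CC(=O)c3ccc(OCOC)cc3Br)cc2c1OC(C)(C)C=C2 | intermediate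
12 | (3R)-3-[2-bromo-4-(methoxymethoxy)phenyl]-1-[2,2-dimethyl-8-(3-methylbut-2-en-1-yl)-2H-chromen-6-yl]-3-hydroxypropan-1-one | CC(C)=CCc1cc(C(=O)C[C@@H](O)c3ccc(OCOC)cc3Br)cc2c1OC(C)(C)C=C2 | intermediate
13 | (1R,3R)-1-[2-bromo-4-(methoxymethoxy)phenyl]-3-[2,2-dimethyl-8-(3-methylbut-2-en-1-yl)-2H-chromen-6-yl]propane-1,3-diol | CC(C)=CCc1cc([C@H](O)C[C@@H](O)c3ccc(OCOC)cc3Br)cc2c1OC(C)(C)C=C2 | intermediate
14 | (2R,4R)-2-[2,2-dimethyl-8-(3-methylbut-2-en-1-yl)-2H-chromen-6-yl]-7-(methoxymethoxy)-3,4-dihydro-2H-chromen-4-ol | CC(C)=CCc1cc([C@H]2C[C@@H](O)c3ccc(OCOC)cc3O2)cc2c1OC(C)(C)C=C2 | intermediate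
15 | (2R)-2-[2,2-dimethyl-8-(3-methylbut-2-en-1-yl)-2H-chromen-6-yl]-7-(methoxymethoxy)-2,3-dihydro-4H-chromen-4-one | CC(C)=CCc1cc([C@H]2CC(=O)c3ccc(OCOC)cc3O2)cc2c1OC(C)(C)C=C2 | intermediate
16 | (2R)-2-[2,2-dimethyl-8-(3-methylbut-2-en-1-yl)-2H-chromen-6-yl]-7-hydroxy-2,3-dihydro-4H-chromen-4-one (ent-abyssinone III) | CC(C)=CCc1cc([C@H]2CC(=O)c3ccc(O)cc3O2)cc2c1OC(C)(C)C=C2 | target

## Step count and risk

Total step count: 9. Longest linear sequence: 8 steps (3 → 5 → 7 → 10 → 11 → 13 → 14 → 15 → 16); the ring A branch (1 → 2) joins at step 5.

Steps least certain to work:

**Step 7 (key step).**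
- Risk: oxidative addition of monovalent copper into the ortho-substituted, unactivated C8a–Br bond may be slow with a hindered secondary alkoxide as the anionic ligand. Over long heating, protodebromination and copper-mediated dehydrogenation of a benzylic carbinol could then gain ground.
- Fallback: the same bond is closed from 13 by a palladium-catalysed Buchwald–Hartwig-type etherification (Pd(OAc)2, a bulky di-tert-butylbiarylphosphine such as t-BuXPhos, Cs2CO3, toluene, 70–80 °C). This changes the metal and the elementary steps: zerovalent palladium inserts into C–Br well below 100 °C, and the bulky ligand drives C–O reductive elimination from the divalent aryl palladium alkoxide ahead of β-hydride elimination. It returns to the route at 14 and makes no new compound (F0).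

**Step 2.**
- Risk: poor C- versus O-selectivity of the ambident phenoxide and over-alkylation at the second ortho carbon, because the ester lowers the nucleophilicity of the ring carbons.
- Fallback: from 3, ortho-iodination (NIS, TsOH cat., MeCN, rt) gives methyl 4-hydroxy-3-iodobenzoate F1. A Stille coupling with tributyl(3-methylbut-2-en-1-yl)stannane (Pd(PPh3)4, DMF, 90 °C) then transfers the prenyl group through its CH2 terminus and returns to the route at 5. The position is fixed by the halogen instead of by phenoxide reactivity.

**Step 5.**
- Risk: self-condensation of 2 and premature closure of the diketone enolate onto the ortho bromide, both favoured by the heat that the electron-rich ester requires.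
- Fallback: from 10, saponification (LiOH, THF–MeOH–H2O) gives 2,2-dimethyl-8-(3-methylbut-2-en-1-yl)-2H-chromene-6-carboxylic acid F2. 1H-Benzotriazole and SOCl2 in CH2Cl2 convert it into (1H-benzotriazol-1-yl)[2,2-dimethyl-8-(3-methylbut-2-en-1-yl)-2H-chromen-6-yl]methanone F3. The lithium enolate of 2 (LiHMDS, 2 equiv, THF, −78 °C) is C-acylated by this activated amide at low temperature, returning at 11.

**Step 6.**
- Risk: stalling after the first reduction, or incomplete catalyst control in the second, since one ketone is electron-rich and the other is flanked by bromine; a mixture containing the syn diol would result.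
- Fallback: setting out from 12, isolated after stopping the transfer hydrogenation at the first reduction, the remaining ketone is reduced under substrate control by the Evans–Saksena method (Me4NBH(OAc)3, MeCN–AcOH, −30 °C). The existing hydroxyl binds boron and delivers hydride intramolecularly to give the 1,3-anti diol, returning at 13 with no new compound (F0).

**Step 9.**
- Risk: acid-promoted addition of methanol or HCl to the prenyl or chromene alkene, or erosion at C2 through ionisation of the p-alkoxybenzylic C2–O1 bond if the acetal cleaves slowly.
- Fallback: from 15, TMSOTf and 2,2'-bipyridyl in CH2Cl2 at 0 °C exchange the methoxymethyl group for a silyl group under buffered, non-protic conditions. This gives (2R)-2-[2,2-dimethyl-8-(3-methylbut-2-en-1-yl)-2H-chromen-6-yl]-7-[(trimethylsilyl)oxy]-2,3-dihydro-4H-chromen-4-one F4, which water cleaves at neutral pH, returning at 16.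

## Further compounds

F0 | step 7 | none | none
F1 | step 2 | methyl 4-hydroxy-3-iodobenzoate | COC(=O)c1ccc(O)c(I)c1
F2 | step 5 | 2,2-dimethyl-8-(3-methylbut-2-en-1-yl)-2H-chromene-6-carboxylic acid | CC(C)=CCc1cc(C(=O)O)cc2c1OC(C)(C)C=C2
F3 | step 5 | (1H-benzotriazol-1-yl)[2,2-dimethyl-8-(3-methylbut-2-en-1-yl)-2H-chromen-6-yl]methanone | CC(C)=CCc1cc(C(=O)n3nnc4ccccc43)cc2c1OC(C)(C)C=C2
F0 | step 6 | none | none
F4 | step 9 | (2R)-2-[2,2-dimethyl-8-(3-methylbut-2-en-1-yl)-2H-chromen-6-yl]-7-[(trimethylsilyl)oxy]-2,3-dihydro-4H-chromen-4-one | CC(C)=CCc1cc([C@H]2CC(=O)c3ccc(O[Si](C)(C)C)cc3O2)cc2c1OC(C)(C)C=C2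
A1 | alternative 1 | (2R)-2-[2,2-dimethyl-8-(3-methylbut-2-en-1-yl)-2H-chromen-6-yl]-7-[(trimethylsilyl)oxy]-2,3-dihydro-4H-chromen-4-one | CC(C)=CCc1cc([C@H]2CC(=O)c3ccc(O[Si](C)(C)C)cc3O2)cc2c1OC(C)(C)C=C2
A2 | alternative 1 | (2R)-2-[2,2-dimethyl-8-(3-methylbut-2-en-1-yl)-2H-chromen-6-yl]-5-(phenylsulfinyl)-2,3-dihydro-4H-pyran-4-one (configuration at sulfur unspecified) | CC(C)=CCc1cc([C@H]2CC(=O)C(S(=O)c3ccccc3)=CO2)cc2c1OC(C)(C)C=C2
A3 | alternative 1 | (E)-1-methoxy-3-(trimethylsilyloxy)buta-1,3-diene | CO/C=C/C(=C)O[Si](C)(C)C
A4 | alternative 1 | 2,2-dimethyl-8-(3-methylbut-2-en-1-yl)-2H-chromene-6-carbaldehyde | CC(C)=CCc1cc(C=O)cc2c1OC(C)(C)C=C2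
A5 | alternative 2 | (2R)-2-[2,2-dimethyl-8-(3-methylbut-2-en-1-yl)-2H-chromen-6-yl]-7-[(triisopropylsilyl)oxy]-2,3-dihydro-4H-chromen-4-one | CC(C)=CCc1cc([C@H]2CC(=O)c3ccc(O[Si](C(C)C)(C(C)C)C(C)C)cc3O2)cc2c1OC(C)(C)C=C2
A6 | alternative 2 | (5R)-5-[2,2-dimethyl-8-(3-methylbut-2-en-1-yl)-2H-chromen-6-yl]-5-(ethynyloxy)pent-1-yn-3-one | CC(C)=CCc1cc([C@H](OC#C)CC(=O)C#C)cc2c1OC(C)(C)C=C2
A7 | alternative 2 | (triisopropylsilyloxy)ethyne | C#CO[Si](C(C)C)(C(C)C)C(C)C
A8 | alternative 3 | (2R)-7-[(tert-butyldimethylsilyl)oxy]-2-[2,2-dimethyl-8-(3-methylbut-2-en-1-yl)-2H-chromen-6-yl]-2,3-dihydro-4H-chromen-4-one | CC(C)=CCc1cc([C@H]2CC(=O)c3ccc(O[Si](C)(C)C(C)(C)C)cc3O2)cc2c1OC(C)(C)C=C2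
A9 | alternative 3 | racemic 7-[(tert-butyldimethylsilyl)oxy]-2-[2,2-dimethyl-8-(3-methylbut-2-en-1-yl)-2H-chromen-6-yl]-4-methylidene-4H-1,3-benzodioxine | CC(C)=CCc1cc(C2OC(=C)c3ccc(O[Si](C)(C)C(C)(C)C)cc3O2)cc2c1OC(C)(C)C=C2
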